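The target is disconnected at the C4–O bond of its (2R,3R,4R) half and at O1–C8a of ring C in its (2S,3R,4R) half, exploiting that O1 sits on the sp2 carbon C8a of ring A, next to the C8 oxygen. A catalytic alkynylation sets C2 as an open-chain carbinol. After semi-reduction, copper-catalysed O-arylation of the (Z)-allylic alcohol onto brominated C8a closes ring C with the C2–O bond untouched. The resulting 2H-chromene lets this single stereocentre direct OsO4 to C3 and C4 in one event. The antipodal chromene, as its epoxide, forges the C4–O–C4 ether; oxidation/reduction then corrects C3.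

Key step: step 7

Remark: (R)-BINOL is assumed to deliver the (1S)-carbinol in step 5; if the sense of induction of this catalyst system is the reverse, the two BINOL antipodes are exchanged between steps 5 and 10.

Step 1
Reactants: 1 2-bromo-3-hydroxy-4-methoxybenzaldehyde
Product: 2 2-bromo-3,4-dihydroxybenzaldehyde
Conditions: BBr3, CH2Cl2, −78 °C to rt; then H2O
Reagents that add atoms: none
Why: Lewis-acid cleavage of an aryl methyl ether (BBr3 demethylation) proceeds through the aryloxyborane and should leave the aldehyde and the aryl bromide intact at low temperature; no stereocentre is involved.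

Step 2
Reactants: 2 2-bromo-3,4-dihydroxybenzaldehyde
Product: 3 3,4-bis(benzyloxy)-2-bromobenzaldehyde
Conditions: BnBr, K2CO3, DMF, 60 °C
Reagents that add atoms: benzyl bromide, BrCc1ccccc1
Why: Williamson etherification of both phenoxides with benzyl bromide installs the hydrogenolysable protecting groups that are carried to the last step.

Step 3
Reactants: 3 3,4-bis(benzyloxy)-2-bromobenzaldehyde
Product: 4 1,2-bis(benzyloxy)-3-bromo-4-ethynylbenzene
Conditions: dimethyl (1-diazo-2-oxopropyl)phosphonate, K2CO3, MeOH/THF, 0 °C to rt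
Reagents that add atoms: dimethyl (1-diazo-2-oxopropyl)phosphonate (Ohira–Bestmann reagent), CC(=O)C(=[N+]=[N-])P(=O)(OC)OC
Why: Seyferth–Gilbert homologation in its Ohira–Bestmann form converts the aldehyde into the terminal alkyne through the alkylidene carbene under mild base that spares the aryl bromide.

Step 4
Reactants: 4 1,2-bis(benzyloxy)-3-bromo-4-ethynylbenzene
Product: 5 ethyl{[3,4-bis(benzyloxy)-2-bromophenyl]ethynyl}zinc (toluene stock solution, kept under argon and divided into two equal portions for steps 5 and 10)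
Conditions: Et2Zn (1.0 equiv), toluene, reflux, argon; then cooled to rt
Reagents that add atoms: diethylzinc, CC[Zn]CC
Why: Deprotonative zincation of a terminal alkyne: the acidic alkyne C–H protonates one ethyl group of Et2Zn with loss of ethane, giving the alkynyl(ethyl)zinc in a single batch that serves both antipodal additions, while the aryl bromide does not exchange with a dialkylzinc without a catalyst.

Step 5
Reactants: 5 ethyl{[3,4-bis(benzyloxy)-2-bromophenyl]ethynyl}zinc (first portion of the stock solution); 6 4-(benzyloxy)benzaldehyde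
Product: 7 (1S)-3-[3,4-bis(benzyloxy)-2-bromophenyl]-1-[4-(benzyloxy)phenyl]prop-2-yn-1-ol
Conditions: (R)-BINOL (20 mol %), Ti(OiPr)4 (50 mol %), CH2Cl2, rt; then 6, rt; H2O quench
Reagents that add atoms: none
Why: Catalytic asymmetric alkynylzinc addition to an aromatic aldehyde (BINOL/Ti(OiPr)4 system) should deliver the alkynyl group of 5 to one enantioface of the titanium-bound aldehyde, so the ligand sets the carbinol stereocentre that becomes C2 of the 2S half.

Step 6
Reactants: 7 (1S)-3-[3,4-bis(benzyloxy)-2-bromophenyl]-1-[4-(benzyloxy)phenyl]prop-2-yn-1-ol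
Product: 8 (1R,2Z)-3-[3,4-bis(benzyloxy)-2-bromophenyl]-1-[4-(benzyloxy)phenyl]prop-2-en-1-ol
Conditions: H2 (1 atm), Pd/CaCO3 poisoned with Pb(OAc)2, quinoline, EtOAc, rt
Reagents that add atoms: none
Why: Lindlar semi-hydrogenation over lead-poisoned Pd/CaCO3 adds H2 syn and should stop at the (Z)-alkene needed for ring closure while leaving the aryl bromide, the benzyl ethers and the carbinol centre untouched (the descriptor changes from S to R only because alkenyl ranks below aryl).

Step 7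
Reactants: 8 (1R,2Z)-3-[3,4-bis(benzyloxy)-2-bromophenyl]-1-[4-(benzyloxy)phenyl]prop-2-en-1-ol
Product: 9 (2R)-7,8-bis(benzyloxy)-2-[4-(benzyloxy)phenyl]-2H-chromene
Conditions: CuI (10 mol %), 3,4,7,8-tetramethyl-1,10-phenanthroline (20 mol %), Cs2CO3, toluene, 80 °C, argon, dark
Reagents that add atoms: none
Why: Ullmann-type intramolecular C–O coupling: Cs2CO3 generates the alkoxide on the phenanthroline-ligated monovalent copper centre, the C8a–Br bond adds oxidatively and C–O reductive elimination forms O1–C8a. The closest known reaction type is the copper- or palladium-catalysed intramolecular etherification of aryl bromides with secondary alcohols, which gives chromans with retention at the carbinol carbon. Ring C is closed as a six-membered ring by intramolecular ipso substitution at C8a, the (Z)-alkene holding the oxygen within reach of that carbon. No stereocentre is created; C2 keeps its configuration because the C2–O bond is never broken, which is what lets the catalytically set carbinol become the ring stereocentre that later controls C3 and C4. The step needs C–O coupling to win over β-hydride loss, alkene isomerisation and electrocyclic ring opening of the product; copper instead of palladium, a single halogen placed at C8a, exclusion of light and air and a moderate temperature should secure this.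

Step 8
Reactants: 9 (2R)-7,8-bis(benzyloxy)-2-[4-(benzyloxy)phenyl]-2H-chromene
Product: 10 (2S,3R,4R)-7,8-bis(benzyloxy)-2-[4-(benzyloxy)phenyl]chromane-3,4-diol
Conditions: OsO4 (2 mol %), NMO, acetone/H2O, 0 °C to rt
Reagents that add atoms: osmium tetroxide, O=[Os](=O)(=O)=O; N-methylmorpholine N-oxide, C[N+]1([O-])CCOCC1; water, O
Why: Upjohn dihydroxylation should add both oxygens suprafacially to C3=C4 from the face opposite the C2 aryl group, so the single C2 centre sets C3 and C4 together as the 2,3-trans-3,4-cis diol (C2 is unchanged; its descriptor becomes S only because C3 now outranks the aryl group).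

Step 9
Reactants: 10 (2S,3R,4R)-7,8-bis(benzyloxy)-2-[4-(benzyloxy)phenyl]chromane-3,4-diol
Product: 11 (2S,3R,4R)-3,7,8-tris(benzyloxy)-2-[4-(benzyloxy)phenyl]chroman-4-ol
Conditions: 2-aminoethyl diphenylborinate (10 mol %), BnBr, Ag2O, MeCN, 40 °C
Reagents that add atoms: benzyl bromide, BrCc1ccccc1
Why: Borinic-acid-catalysed regioselective O-alkylation of a cis-1,2-diol should benzylate the more nucleophilic equatorial O3 of the tetracoordinate borinate and leave the pseudo-axial benzylic 4-OH free as the later nucleophile, with no stereocentre changed.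

Step 10
Reactants: 5 ethyl{[3,4-bis(benzyloxy)-2-bromophenyl]ethynyl}zinc (second portion of the stock solution); 6 4-(benzyloxy)benzaldehyde
Product: 12 (1R)-3-[3,4-bis(benzyloxy)-2-bromophenyl]-1-[4-(benzyloxy)phenyl]prop-2-yn-1-ol
Conditions: (S)-BINOL (20 mol %), Ti(OiPr)4 (50 mol %), CH2Cl2, rt; then 6, rt; H2O quench
Reagents that add atoms: none
Why: The same catalytic asymmetric alkynylzinc addition as in step 5, run with the antipodal BINOL, should attack the other enantioface and give the mirror-image carbinol needed for the 2R half.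

Step 11
Reactants: 12 (1R)-3-[3,4-bis(benzyloxy)-2-bromophenyl]-1-[4-(benzyloxy)phenyl]prop-2-yn-1-ol
Product: 13 (1S,2Z)-3-[3,4-bis(benzyloxy)-2-bromophenyl]-1-[4-(benzyloxy)phenyl]prop-2-en-1-ol
Conditions: H2 (1 atm), Pd/CaCO3 poisoned with Pb(OAc)2, quinoline, EtOAc, rt
Reagents that add atoms: none
Why: Lindlar semi-hydrogenation as in step 6 should give the (Z)-alkene with the carbinol centre unchanged.

Step 12
Reactants: 13 (1S,2Z)-3-[3,4-bis(benzyloxy)-2-bromophenyl]-1-[4-(benzyloxy)phenyl]prop-2-en-1-ol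
Product: 14 (2S)-7,8-bis(benzyloxy)-2-[4-(benzyloxy)phenyl]-2H-chromene
Conditions: CuI (10 mol %), 3,4,7,8-tetramethyl-1,10-phenanthroline (20 mol %), Cs2CO3, toluene, 80 °C, argon, dark
Reagents that add atoms: none
Why: Ullmann-type intramolecular O-arylation as in step 7 forms the aryl–oxygen bond without breaking the carbinol C–O bond, so the configuration is retained and the antipodal 2H-chromene should result.

Step 13
Reactants: 14 (2S)-7,8-bis(benzyloxy)-2-[4-(benzyloxy)phenyl]-2H-chromene; 11 (2S,3R,4R)-3,7,8-tris(benzyloxy)-2-[4-(benzyloxy)phenyl]chroman-4-ol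
Product: 16 (2R,3S,4R)-7,8-bis(benzyloxy)-2-[4-(benzyloxy)phenyl]-4-{[(2S,3R,4R)-3,7,8-tris(benzyloxy)-2-[4-(benzyloxy)phenyl]chroman-4-yl]oxy}chroman-3-ol, via 3,4-epoxychromane 15 (not isolated)
Conditions: 14 (1.5 equiv), DMDO (acetone solution), CH2Cl2, −40 °C, volatiles removed cold; then 11, Zn(OTf)2 (10 mol %), 4 Å MS, CH2Cl2, −40 to 0 °C
Reagents that add atoms: dimethyldioxirane, CC1(C)OO1
Why: Dioxirane epoxidation followed by Lewis-acid-assisted epoxide alcoholysis: DMDO should epoxidise C3=C4 anti to the C2 aryl group, and alcohol 11 should then open the benzylic C4–O bond (activated by O1 and the C7 oxygen) with inversion, trans to the C3 oxygen, which sets C4 of the 2R half as 4R and leaves a 3,4-trans 3-OH.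

Step 14
Reactants: 16 (2R,3S,4R)-7,8-bis(benzyloxy)-2-[4-(benzyloxy)phenyl]-4-{[(2S,3R,4R)-3,7,8-tris(benzyloxy)-2-[4-(benzyloxy)phenyl]chroman-4-yl]oxy}chroman-3-ol
Product: 17 (2R,4R)-7,8-bis(benzyloxy)-2-[4-(benzyloxy)phenyl]-4-{[(2S,3R,4R)-3,7,8-tris(benzyloxy)-2-[4-(benzyloxy)phenyl]chroman-4-yl]oxy}chroman-3-one
Conditions: Dess–Martin periodinane, pyridine, CH2Cl2, 0 °C to rt
Reagents that add atoms: none
Why: Dess–Martin oxidation of the only free hydroxyl (3-OH of the 2R half) under buffered conditions should give the chroman-3-one without epimerising C2 or C4, erasing the wrongly configured C3.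

Step 15
Reactants: 17 (2R,4R)-7,8-bis(benzyloxy)-2-[4-(benzyloxy)phenyl]-4-{[(2S,3R,4R)-3,7,8-tris(benzyloxy)-2-[4-(benzyloxy)phenyl]chroman-4-yl]oxy}chroman-3-one
Product: 18 (2R,3R,4R)-7,8-bis(benzyloxy)-2-[4-(benzyloxy)phenyl]-4-{[(2S,3R,4R)-3,7,8-tris(benzyloxy)-2-[4-(benzyloxy)phenyl]chroman-4-yl]oxy}chroman-3-ol
Conditions: LiBH(s-Bu)3, THF, −78 °C; then H2O
Reagents that add atoms: none
Why: Substrate-controlled reduction of a cyclic ketone by a bulky borohydride: the hydride should attack C3 from the face opposite the cis-disposed C2 aryl and C4 alkoxy groups (equatorial attack), giving the axial 3R alcohol and thus the all-cis 2R,3R,4R half.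

Step 16
Reactants: 18 (2R,3R,4R)-7,8-bis(benzyloxy)-2-[4-(benzyloxy)phenyl]-4-{[(2S,3R,4R)-3,7,8-tris(benzyloxy)-2-[4-(benzyloxy)phenyl]chroman-4-yl]oxy}chroman-3-ol
Product: 19 (2R,3R,4R)-2-(4-hydroxyphenyl)-4-{[(2S,3R,4R)-3,7,8-trihydroxy-2-(4-hydroxyphenyl)chroman-4-yl]oxy}chromane-3,7,8-triol
Conditions: H2 (1 atm), Pd(OH)2/C, EtOAc/MeOH, rt, stopped at complete debenzylation
Reagents that add atoms: none
Why: Catalytic hydrogenolysis under neutral conditions should cleave the six aryl benzyl ethers and the one alkyl benzyl ether, while the hindered ring-bound C2–O and C4–O benzylic ethers, which are much slower to cleave, are retained.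

Compound list
1 | 2-bromo-3-hydroxy-4-methoxybenzaldehyde | O=Cc1ccc(OC)c(O)c1Br | starting material
2 | 2-bromo-3,4-dihydroxybenzaldehyde | O=Cc1ccc(O)c(O)c1Br | intermediate
3 | 3,4-bis(benzyloxy)-2-bromobenzaldehyde | O=Cc1ccc(OCc2ccccc2)c(OCc2ccccc2)c1Br | intermediate
4 | 1,2-bis(benzyloxy)-3-bromo-4-ethynylbenzene | C#Cc1ccc(OCc2ccccc2)c(OCc2ccccc2)c1Br | intermediate
5 | ethyl{[3,4-bis(benzyloxy)-2-bromophenyl]ethynyl}zinc (toluene stock solution) | CC[Zn]C#Cc1ccc(OCc2ccccc2)c(OCc2ccccc2)c1Br | intermediate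
6 | 4-(benzyloxy)benzaldehyde | O=Cc1ccc(OCc2ccccc2)cc1 | starting material
7 | (1S)-3-[3,4-bis(benzyloxy)-2-bromophenyl]-1-[4-(benzyloxy)phenyl]prop-2-yn-1-ol | Brc1c(C#C[C@H](c2ccc(OCc5ccccc5)cc2)O)ccc(OCc5ccccc5)c1OCc5ccccc5 | intermediate
8 | (1R,2Z)-3-[3,4-bis(benzyloxy)-2-bromophenyl]-1-[4-(benzyloxy)phenyl]prop-2-en-1-ol | Brc1c(/C=C\[C@H](c2ccc(OCc5ccccc5)cc2)O)ccc(OCc5ccccc5)c1OCc5ccccc5 | intermediate
9 | (2R)-7,8-bis(benzyloxy)-2-[4-(benzyloxy)phenyl]-2H-chromene | C1=C[C@H](c2ccc(OCc5ccccc5)cc2)Oc2c1ccc(OCc5ccccc5)c2OCc5ccccc5 | intermediate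
10 | (2S,3R,4R)-7,8-bis(benzyloxy)-2-[4-(benzyloxy)phenyl]chromane-3,4-diol (2,3-trans-3,4-cis) | O[C@@H]1c2ccc(OCc5ccccc5)c(OCc5ccccc5)c2O[C@@H](c2ccc(OCc5ccccc5)cc2)[C@@H]1O | intermediate
11 | (2S,3R,4R)-3,7,8-tris(benzyloxy)-2-[4-(benzyloxy)phenyl]chroman-4-ol | O[C@@H]1c2ccc(OCc5ccccc5)c(OCc5ccccc5)c2O[C@@H](c2ccc(OCc5ccccc5)cc2)[C@@H]1OCc5ccccc5 | intermediate
12 | (1R)-3-[3,4-bis(benzyloxy)-2-bromophenyl]-1-[4-(benzyloxy)phenyl]prop-2-yn-1-ol | Brc1c(C#C[C@@H](c2ccc(OCc5ccccc5)cc2)O)ccc(OCc5ccccc5)c1OCc5ccccc5 | intermediate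
13 | (1S,2Z)-3-[3,4-bis(benzyloxy)-2-bromophenyl]-1-[4-(benzyloxy)phenyl]prop-2-en-1-ol | Brc1c(/C=C\[C@@H](c2ccc(OCc5ccccc5)cc2)O)ccc(OCc5ccccc5)c1OCc5ccccc5 | intermediate
14 | (2S)-7,8-bis(benzyloxy)-2-[4-(benzyloxy)phenyl]-2H-chromene | C1=C[C@@H](c2ccc(OCc5ccccc5)cc2)Oc2c1ccc(OCc5ccccc5)c2OCc5ccccc5 | intermediate
15 | (2R,3S,4S)-7,8-bis(benzyloxy)-2-[4-(benzyloxy)phenyl]-3,4-epoxychromane (oxirane on the face opposite the 2-aryl group) | O(Cc5ccccc5)c1ccc([C@H]2Oc3c(ccc(OCc5ccccc5)c3OCc5ccccc5)[C@@H]4O[C@H]24)cc1 | intermediate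
16 | (2R,3S,4R)-7,8-bis(benzyloxy)-2-[4-(benzyloxy)phenyl]-4-{[(2S,3R,4R)-3,7,8-tris(benzyloxy)-2-[4-(benzyloxy)phenyl]chroman-4-yl]oxy}chroman-3-ol | O(Cc5ccccc5)c1ccc([C@H]2Oc3c(ccc(OCc5ccccc5)c3OCc5ccccc5)[C@@H](O[C@@H]3c4ccc(OCc5ccccc5)c(OCc5ccccc5)c4O[C@@H](c4ccc(OCc5ccccc5)cc4)[C@@H]3OCc5ccccc5)[C@@H]2O)cc1 | intermediate
17 | (2R,4R)-7,8-bis(benzyloxy)-2-[4-(benzyloxy)phenyl]-4-{[(2S,3R,4R)-3,7,8-tris(benzyloxy)-2-[4-(benzyloxy)phenyl]chroman-4-yl]oxy}chroman-3-one | O(Cc5ccccc5)c1ccc([C@H]2Oc3c(ccc(OCc5ccccc5)c3OCc5ccccc5)[C@@H](O[C@@H]3c4ccc(OCc5ccccc5)c(OCc5ccccc5)c4O[C@@H](c4ccc(OCc5ccccc5)cc4)[C@@H]3OCc5ccccc5)C2=O)cc1 | intermediate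
18 | (2R,3R,4R)-7,8-bis(benzyloxy)-2-[4-(benzyloxy)phenyl]-4-{[(2S,3R,4R)-3,7,8-tris(benzyloxy)-2-[4-(benzyloxy)phenyl]chroman-4-yl]oxy}chroman-3-ol | O(Cc5ccccc5)c1ccc([C@H]2Oc3c(ccc(OCc5ccccc5)c3OCc5ccccc5)[C@@H](O[C@@H]3c4ccc(OCc5ccccc5)c(OCc5ccccc5)c4O[C@@H](c4ccc(OCc5ccccc5)cc4)[C@@H]3OCc5ccccc5)[C@H]2O)cc1 | intermediate
19 | (2R,3R,4R)-2-(4-hydroxyphenyl)-4-{[(2S,3R,4R)-3,7,8-trihydroxy-2-(4-hydroxyphenyl)chroman-4-yl]oxy}chromane-3,7,8-triol | Oc1ccc([C@H]2Oc3c(ccc(O)c3O)[C@@H](O[C@@H]3c4ccc(O)c(O)c4O[C@@H](c4ccc(O)cc4)[C@@H]3O)[C@H]2O)cc1 | target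

Total step count: 16. Longest linear sequence: 13 steps (steps 1 to 9, then 13 to 16).

Steps most likely to fail

Step 13. The labile benzylic epoxide 15 may rearrange by hydride shift, or be captured by traces of water, faster than the hindered pseudo-axial alcohol 11 adds; a long-lived C4 cation would also erode the trans selectivity. The fallback replaces epoxide alcoholysis by thiophilic activation, leaving from 14 and rejoining at 16. Compound 14 is epoxidised as before (DMDO, CH2Cl2, −40 °C) and the crude epoxide 15 is opened at once at C4 with phenylmethanethiol to give the stable (2R,3R,4R)-4-(benzylsulfanyl)-7,8-bis(benzyloxy)-2-[4-(benzyloxy)phenyl]chroman-3-ol F1. AgBF4 with 2,6-di-tert-butyl-4-methylpyridine in THF/CH2Cl2 at 0 °C should then ionise only the C4–S bond in the presence of 11, which adds to the C4 cation trans to the 3-OH to give 16.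

Step 7. The doubly activated allylic carbinol may be oxidised or isomerised under hot basic copper conditions, oxidative addition at the doubly ortho-substituted C8a–Br bond may be slow, and enantiopurity may be eroded by reversible electrocyclic ring opening of the 2H-chromene at 80 °C. The fallback forms the same O1–C8a bond by oxidative coupling of an arylboron at room temperature, leaving from 8 and rejoining at 9. Bromine–lithium exchange on the lithium alkoxide of 8 (n-BuLi, 2.2 equiv, THF, −78 °C) and quench with 2-isopropoxy-4,4,5,5-tetramethyl-1,3,2-dioxaborolane should give (1R,2Z)-3-[3,4-bis(benzyloxy)-2-(4,4,5,5-tetramethyl-1,3,2-dioxaborolan-2-yl)phenyl]-1-[4-(benzyloxy)phenyl]prop-2-en-1-ol F2. Chan–Lam etherification (catalytic Cu(OAc)2, pyridine, 4 Å MS, O2, CH2Cl2, rt) then closes ring C to 9.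

Step 9. Discrimination between O3 and O4 may be insufficient, or double benzylation may occur. The fallback changes the oxidation state at C4 instead of relying on regioselective alkylation, leaving from 10 and rejoining at 11. MnO2 (CH2Cl2, rt) should oxidise only the benzylic 4-OH to give (2S,3S)-7,8-bis(benzyloxy)-2-[4-(benzyloxy)phenyl]-3-hydroxychroman-4-one F3. BnBr/Ag2O (CH2Cl2, rt) benzylates its single hydroxyl to give (2S,3S)-3,7,8-tris(benzyloxy)-2-[4-(benzyloxy)phenyl]chroman-4-one F4. LiBH(s-Bu)3 (THF, −78 °C) should reduce the ketone by equatorial attack, trans to the 3-benzyloxy group, to give 11.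

Further compounds
F1 | step 13 | (2R,3R,4R)-4-(benzylsulfanyl)-7,8-bis(benzyloxy)-2-[4-(benzyloxy)phenyl]chroman-3-ol | O(Cc5ccccc5)c1ccc([C@H]2Oc3c(ccc(OCc5ccccc5)c3OCc5ccccc5)[C@@H](SCc5ccccc5)[C@@H]2O)cc1
F2 | step 7 | (1R,2Z)-3-[3,4-bis(benzyloxy)-2-(4,4,5,5-tetramethyl-1,3,2-dioxaborolan-2-yl)phenyl]-1-[4-(benzyloxy)phenyl]prop-2-en-1-ol | CC1(C)OB(OC1(C)C)c1c(/C=C\[C@H](c2ccc(OCc5ccccc5)cc2)O)ccc(OCc5ccccc5)c1OCc5ccccc5
F3 | step 9 | (2S,3S)-7,8-bis(benzyloxy)-2-[4-(benzyloxy)phenyl]-3-hydroxychroman-4-one | O=C1c2ccc(OCc5ccccc5)c(OCc5ccccc5)c2O[C@@H](c2ccc(OCc5ccccc5)cc2)[C@@H]1O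
F4 | step 9 | (2S,3S)-3,7,8-tris(benzyloxy)-2-[4-(benzyloxy)phenyl]chroman-4-one | O=C1c2ccc(OCc5ccccc5)c(OCc5ccccc5)c2O[C@@H](c2ccc(OCc5ccccc5)cc2)[C@@H]1OCc5ccccc5
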